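**Strategy.** Ring A is disconnected completely: the flavone is traced back to a 2-aryl-4-pyranone (rings C and B) carrying a diazoacetyl group on C6, and to a silyloxyacetylene. The key step exploits the meta relationship of O5 and O7 on ring A (C4a, C5, C6, C7, C8, C8a), the resorcinol pattern that a vinylketene and an oxygenated alkyne deliver. In one operation Wolff rearrangement, ketene–alkyne cycloaddition, four-electron opening and six-electron closure build ring A, forming C5–C6, C7–C8 and C4a–C5 (C8–C8a arises in the Wolff shift), and leave the two oxygens differentiated: O5 as free chelated phenol, O7 as silyl ether, the later sulfation site.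

Key step: step 7

Assumption: the target is taken as the free hydrogen sulfate as drawn; the sulfate is carried as its sodium salt and protonated only in the last operation. Flavone numbering (O1, C2–C4, C4a, C5–C8, C8a, primes for ring B) is used unless "pyranone" is written in front of a locant.

**Step 1**
Reactants: 1 3-hydroxy-4-methoxyacetophenone
Product: 2 1-[3-(benzyloxy)-4-methoxyphenyl]ethan-1-one
Conditions: BnBr, K2CO3, DMF, 50 °C
Reagents that add atoms: benzyl bromide, BrCc1ccccc1
Why: Williamson ether synthesis, in which the phenoxide formed by K2CO3 displaces bromide from the benzylic halide while the methyl ketone is untouched by the weak base.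

**Step 2**
Reactants: 2 1-[3-(benzyloxy)-4-methoxyphenyl]ethan-1-one; 3 ethyl acetate
Product: 4 1-[3-(benzyloxy)-4-methoxyphenyl]butane-1,3-dione
Conditions: NaH, EtOAc (3 equiv), THF, 0 °C to reflux; 1 M HCl
Reagents that add atoms: ethyl acetate (3), CCOC(C)=O
Why: Crossed Claisen condensation, in which the sodium enolate of the aryl methyl ketone is acylated by ethyl acetate and the equilibrium is pulled forward by deprotonation of the 1,3-diketone, released on acidification.

**Step 3**
Reactants: 4 1-[3-(benzyloxy)-4-methoxyphenyl]butane-1,3-dione; 5 diethyl oxalate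
Product: 7 ethyl 6-[3-(benzyloxy)-4-methoxyphenyl]-4-oxo-4H-pyran-2-carboxylate, via triketo ester 6 (not isolated)
Conditions: (CO2Et)2, NaOEt (2.2 equiv), EtOH, 0 to 50 °C; cold 1 M HCl; then p-TsOH·H2O (cat.), toluene, reflux (Dean–Stark)
Reagents that add atoms: diethyl oxalate (5), CCOC(=O)C(=O)OCC
Why: Claisen condensation of the terminal methyl group with the non-enolizable oxalate under thermodynamic control (acylation at the central carbon reverts), followed by acid-catalysed cyclodehydration of the 1,3,5-tricarbonyl chain to the 4-pyranone, the standard entry to 6-aryl-4-oxo-4H-pyran-2-carboxylates; anhydrous sulfonic acid should leave the benzyl ether intact.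

**Step 4**
Reactants: 7 ethyl 6-[3-(benzyloxy)-4-methoxyphenyl]-4-oxo-4H-pyran-2-carboxylate
Product: 8 6-[3-(benzyloxy)-4-methoxyphenyl]-4-oxo-4H-pyran-2-carboxylic acid
Conditions: LiOH·H2O (1.1 equiv), THF/H2O, 0 °C; 1 M HCl to pH 2
Reagents that add atoms: lithium hydroxide, [Li+].[OH-]
Why: Saponification of the activated ester with one equivalent of hydroxide at 0 °C should outrun attack on the pyranone ring, and any ring-opened triketo acid recloses on acidification.

**Step 5**
Reactants: 8 6-[3-(benzyloxy)-4-methoxyphenyl]-4-oxo-4H-pyran-2-carboxylic acid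
Product: 10 2-[3-(benzyloxy)-4-methoxyphenyl]-6-(2-diazoacetyl)-4H-pyran-4-one, via acid chloride 9 (not isolated)
Conditions: SOCl2, DMF (cat.), toluene, 60 °C; evaporate; CH2N2 (3 equiv, Et2O), THF, 0 °C, dark; AcOH quench
Reagents that add atoms: diazomethane, C=[N+]=[N-]
Why: Acid chloride formation as practised for chromone-2-carboxylic acids, then acylation of diazomethane (first stage of the Arndt–Eistert sequence); the acyl chloride has no α-hydrogen, so no ketene pathway competes, and the second equivalent of diazomethane consumes the HCl that would otherwise give the chloromethyl ketone.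

**Step 6**
Reactants: 11 acetylene
Product: 14 (ethynyloxy)triisopropylsilane, via lithium acetylide 12 (not isolated), via lithium ethynolate 13 (not isolated)
Conditions: HC≡CH (excess), n-BuLi, THF, −78 °C; t-BuOOLi (from t-BuOOH, LiN(SiMe3)2), −78 to −20 °C under HC≡CH; i-Pr3SiOTf, −78 to 0 °C; pentane, cold NaHCO3 (aq), bulb-to-bulb distillation
Reagents that add atoms: tert-butyl hydroperoxide, CC(C)(C)OO; triisopropylsilyl trifluoromethanesulfonate, CC(C)[Si](OS(=O)(=O)C(F)(F)F)(C(C)C)C(C)C
Why: Oxidation of a lithium acetylide by lithium tert-butyl peroxide (attack of the acetylide carbon on the O–O bond) gives the ynolate, and the bulky silyl triflate should trap this ambident anion on oxygen, as in the established preparation of 1-siloxy-1-alkynes from terminal alkynes.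

**Step 7**
Reactants: 10 2-[3-(benzyloxy)-4-methoxyphenyl]-6-(2-diazoacetyl)-4H-pyran-4-one; 14 (ethynyloxy)triisopropylsilane
Product: 19 2-[3-(benzyloxy)-4-methoxyphenyl]-5-hydroxy-7-[(triisopropylsilyl)oxy]-4H-chromen-4-one, via pyranonylketene 15 (not isolated), via siloxycyclobutenone 16 (not isolated), via dienylketene 17 (not isolated), via dienone 18 (not isolated)
Conditions: 14 (2 equiv), 450 nm LED, ClCH2CH2Cl (degassed), rt; then 80 °C
Reagents that add atoms: (ethynyloxy)triisopropylsilane (14), C#CO[Si](C(C)C)(C(C)C)C(C)C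
Why: Blue light should excite only the diazo ketone, whose Wolff rearrangement shifts pyranone C6 (future C8a) from the acyl carbon to the diazo carbon (future C8) and gives ketene 15, a vinylketene whose vinyl unit is the pyranone C5=C6 bond; the siloxyalkyne adds across the ketene C=C in a (2+2) cycloaddition to cyclobutenone 16, which on warming opens by four-electron electrocyclic cleavage to dienylketene 17. Ring A is then closed by a thermal disrotatory six-electron electrocyclization of 17, in which the ketene carbon (future C5) bonds to pyranone C5 (future C4a), and dienone 18 enolizes to the aromatic, hydrogen-bonded 5-phenol. The closest known reaction type is the Danheiser benzannulation in its photo-Wolff (diazo ketone) form with siloxyalkynes, established for alkenyl, aryl and five-membered heteroaryl diazomethyl ketones; a 4-pyranone has not served as the vinyl component, which is why the risk of the route sits here. No stereocentre is created, the sp3 centres of 16 and 18 being transient. The selectivity needed is the orientation of the (2+2) step: the unsubstituted alkyne carbon is the nucleophilic terminus and bonds to the ketene carbonyl carbon, so the silyloxy carbon becomes C7, meta to the 5-hydroxyl, while the site of closure is fixed because pyranone C5–H is the only position flanking the ketenyl-bearing carbon. Light of 450 nm is chosen because the arylpyranone and the flavone formed should not absorb it, which avoids the ultraviolet photoisomerization of 4-pyranones.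

**Step 8**
Reactants: 19 2-[3-(benzyloxy)-4-methoxyphenyl]-5-hydroxy-7-[(triisopropylsilyl)oxy]-4H-chromen-4-one
Product: 20 2-[3-(benzyloxy)-4-methoxyphenyl]-5,7-dihydroxy-4H-chromen-4-one
Conditions: Bu4NF, AcOH, THF, 0 °C
Reagents that add atoms: none
Why: Fluoride-induced cleavage of an aryl silyl ether, driven by the Si–F bond and buffered with acetic acid so that the acidic 7-phenol is released without base-mediated side reactions.

**Step 9**
Reactants: 20 2-[3-(benzyloxy)-4-methoxyphenyl]-5,7-dihydroxy-4H-chromen-4-one
Product: 21 sodium 2-[3-(benzyloxy)-4-methoxyphenyl]-5-hydroxy-4-oxo-4H-chromen-7-yl sulfate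
Conditions: SO3·pyridine (2 equiv), pyridine, rt; NaHCO3 (aq); C18 silica
Reagents that add atoms: sulfur trioxide–pyridine complex, O=S(=O)([O-])[n+]1ccccc1; sodium hydrogen carbonate, [Na+].OC([O-])=O
Why: O-Sulfation of a phenol with an SO3–amine complex; the 5-hydroxyl is deactivated by its hydrogen bond to the C4 carbonyl and O3' is benzylated, so only the acidic 7-hydroxyl should react, and hydrogen carbonate exchange gives the sodium salt.

**Step 10**
Reactants: 21 sodium 2-[3-(benzyloxy)-4-methoxyphenyl]-5-hydroxy-4-oxo-4H-chromen-7-yl sulfate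
Product: 23 5-hydroxy-2-(3-hydroxy-4-methoxyphenyl)-4-oxo-4H-chromen-7-yl hydrogen sulfate (luteolin 4'-methyl ether 7-sulfate), via sodium salt 22 (not isolated)
Conditions: H2 (1 atm), 10% Pd/C, MeOH/H2O, rt; filter; HCl (0.1 M, 1.0 equiv), 0 °C; C18 desalting, freeze-drying
Reagents that add atoms: none
Why: Catalytic hydrogenolysis of the benzyl aryl ether, to which the sulfate monoester anion and the flavone C2=C3 bond should be inert at 1 atm, followed by protonation with one equivalent of cold dilute acid and removal of water by freeze-drying to limit acid-catalysed sulfate hydrolysis.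

**Compound list**

1 | 3-hydroxy-4-methoxyacetophenone | CC(=O)c1ccc(OC)c(O)c1 | starting material
2 | 1-[3-(benzyloxy)-4-methoxyphenyl]ethan-1-one | CC(=O)c1ccc(OC)c(OCc2ccccc2)c1 | intermediate
3 | ethyl acetate | CCOC(C)=O | starting material
4 | 1-[3-(benzyloxy)-4-methoxyphenyl]butane-1,3-dione | CC(=O)CC(=O)c1ccc(OC)c(OCc2ccccc2)c1 | intermediate
5 | diethyl oxalate | CCOC(=O)C(=O)OCC | starting material
6 | ethyl 6-[3-(benzyloxy)-4-methoxyphenyl]-2,4,6-trioxohexanoate | CCOC(=O)C(=O)CC(=O)CC(=O)c1ccc(OC)c(OCc2ccccc2)c1 | intermediate (not isolated)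
7 | ethyl 6-[3-(benzyloxy)-4-methoxyphenyl]-4-oxo-4H-pyran-2-carboxylate | CCOC(=O)c1cc(=O)cc(-c2ccc(OC)c(OCc3ccccc3)c2)o1 | intermediate
8 | 6-[3-(benzyloxy)-4-methoxyphenyl]-4-oxo-4H-pyran-2-carboxylic acid | OC(=O)c1cc(=O)cc(-c2ccc(OC)c(OCc3ccccc3)c2)o1 | intermediate
9 | 6-[3-(benzyloxy)-4-methoxyphenyl]-4-oxo-4H-pyran-2-carbonyl chloride | ClC(=O)c1cc(=O)cc(-c2ccc(OC)c(OCc3ccccc3)c2)o1 | intermediate (not isolated)
10 | 2-[3-(benzyloxy)-4-methoxyphenyl]-6-(2-diazoacetyl)-4H-pyran-4-one | COc1ccc(-c2cc(=O)cc(C(=O)C=[N+]=[N-])o2)cc1OCc1ccccc1 | intermediate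
11 | acetylene | C#C | starting material
12 | lithium acetylide | [Li]C#C | intermediate (not isolated)
13 | lithium ethynolate | [Li+].[O-]C#C | intermediate (not isolated)
14 | (ethynyloxy)triisopropylsilane | C#CO[Si](C(C)C)(C(C)C)C(C)C | intermediate
15 | 2-{6-[3-(benzyloxy)-4-methoxyphenyl]-4-oxo-4H-pyran-2-yl}ethen-1-one (pyranonylketene) | O=C=Cc1cc(=O)cc(-c2ccc(OC)c(OCc3ccccc3)c2)o1 | intermediate (not isolated)
16 | 4-{6-[3-(benzyloxy)-4-methoxyphenyl]-4-oxo-4H-pyran-2-yl}-3-[(triisopropylsilyl)oxy]cyclobut-2-en-1-one, racemic | O=C1C=C(O[Si](C(C)C)(C(C)C)C(C)C)C1c1cc(=O)cc(-c2ccc(OC)c(OCc3ccccc3)c2)o1 | intermediate (not isolated)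
17 | (3E)-4-{6-[3-(benzyloxy)-4-methoxyphenyl]-4-oxo-4H-pyran-2-yl}-3-[(triisopropylsilyl)oxy]buta-1,3-dien-1-one | O=C=C/C(O[Si](C(C)C)(C(C)C)C(C)C)=C\c1cc(=O)cc(-c2ccc(OC)c(OCc3ccccc3)c2)o1 | intermediate (not isolated)
18 | 2-[3-(benzyloxy)-4-methoxyphenyl]-7-[(triisopropylsilyl)oxy]-4aH-chromene-4,5-dione, racemic at C4a | O=C1C=C(O[Si](C(C)C)(C(C)C)C(C)C)C=C2OC(-c3ccc(OC)c(OCc4ccccc4)c3)=CC(=O)C12 | intermediate (not isolated)
19 | 2-[3-(benzyloxy)-4-methoxyphenyl]-5-hydroxy-7-[(triisopropylsilyl)oxy]-4H-chromen-4-one | COc1ccc(-c2cc(=O)c3c(O)cc(O[Si](C(C)C)(C(C)C)C(C)C)cc3o2)cc1OCc1ccccc1 | intermediate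
20 | 2-[3-(benzyloxy)-4-methoxyphenyl]-5,7-dihydroxy-4H-chromen-4-one | COc1ccc(-c2cc(=O)c3c(O)cc(O)cc3o2)cc1OCc1ccccc1 | intermediate
21 | sodium 2-[3-(benzyloxy)-4-methoxyphenyl]-5-hydroxy-4-oxo-4H-chromen-7-yl sulfate | COc1ccc(-c2cc(=O)c3c(O)cc(OS(=O)(=O)[O-])cc3o2)cc1OCc1ccccc1.[Na+] | intermediate
22 | sodium 5-hydroxy-2-(3-hydroxy-4-methoxyphenyl)-4-oxo-4H-chromen-7-yl sulfate | COc1ccc(-c2cc(=O)c3c(O)cc(OS(=O)(=O)[O-])cc3o2)cc1O.[Na+] | intermediate (not isolated)
23 | 5-hydroxy-2-(3-hydroxy-4-methoxyphenyl)-4-oxo-4H-chromen-7-yl hydrogen sulfate (luteolin 4'-methyl ether 7-sulfate) | COc1ccc(-c2cc(=O)c3c(O)cc(OS(=O)(=O)O)cc3o2)cc1O | target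

**Step count.** Total: 10 steps. Longest linear sequence: 9 steps (steps 1 to 5 and 7 to 10); step 6 is a one-step side branch.

**Steps most likely to fail**

Step 7. The ketene may be consumed by dimerization or by adventitious nucleophiles before it meets the alkyne, or the six-electron closure onto the pyranone may be slow enough for the cyclobutenone or dienylketene to decompose on heating. The fallback gives up building ring A and uses known flavone chemistry. It sets out from 2: haloform oxidation (NaOCl, NaOH, dioxane/H2O) should give 3-(benzyloxy)-4-methoxybenzoic acid F1, and SOCl2 converts this into 3-(benzyloxy)-4-methoxybenzoyl chloride F2. C-Aroylation of the lithium polyanion of commercial 2',4',6'-trihydroxyacetophenone (LiN(SiMe3)2, 4 equiv, THF, −78 °C to rt) with F2 should give 1-[3-(benzyloxy)-4-methoxyphenyl]-3-(2,4,6-trihydroxyphenyl)propane-1,3-dione F3. Acid cyclodehydration of F3 (p-TsOH·H2O cat., AcOH, 90 °C) closes ring C, and the fallback comes back to the route at 20.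

Step 6. Lithium acetylide may disproportionate to insoluble dilithium acetylide before it is oxidized, the ynolate may be silylated on carbon to give a silylketene, and the siloxyalkyne may hydrolyse or isomerize during isolation. The fallback generates the same ynolate by ring fragmentation instead of oxidation. It replaces acetylene 11 as the two-carbon source by commercial 3-phenylisoxazole: n-BuLi in THF at −78 °C should give 5-lithio-3-phenylisoxazole F4, which on warming fragments to benzonitrile and lithium ethynolate. The fallback comes back to the route at 13, which is silylated with i-Pr3SiOTf as in step 6 to give 14.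

Step 10. Debenzylation of the sparingly soluble salt may stall, hydrogenation may run on into the C2–C3 double bond, and the sulfate monoester may be lost by acid-catalysed hydrolysis during protonation and concentration. The fallback carries the sulfate as a neutral, chromatographable diester. It sets out from 20: 2,2,2-trichloroethyl chlorosulfate, Et3N and DMAP in THF should give 2-[3-(benzyloxy)-4-methoxyphenyl]-5-hydroxy-4-oxo-4H-chromen-7-yl 2,2,2-trichloroethyl sulfate F5. Transfer hydrogenolysis (HCO2NH4, 10% Pd/C, MeOH, rt) removes the trichloroethyl group by reductive fragmentation and the benzyl ether in the same operation, giving ammonium 5-hydroxy-2-(3-hydroxy-4-methoxyphenyl)-4-oxo-4H-chromen-7-yl sulfate F6. Protonation as in step 10 brings the fallback back to the route at 23.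

**Further compounds**

F1 | step 7 | 3-(benzyloxy)-4-methoxybenzoic acid | OC(=O)c1ccc(OC)c(OCc2ccccc2)c1
F2 | step 7 | 3-(benzyloxy)-4-methoxybenzoyl chloride | ClC(=O)c1ccc(OC)c(OCc2ccccc2)c1
F3 | step 7 | 1-[3-(benzyloxy)-4-methoxyphenyl]-3-(2,4,6-trihydroxyphenyl)propane-1,3-dione | O=C(CC(=O)c1c(O)cc(O)cc1O)c1ccc(OC)c(OCc2ccccc2)c1
F4 | step 6 | 5-lithio-3-phenylisoxazole | [Li]c1cc(-c2ccccc2)no1
F5 | step 10 | 2-[3-(benzyloxy)-4-methoxyphenyl]-5-hydroxy-4-oxo-4H-chromen-7-yl 2,2,2-trichloroethyl sulfate | COc1ccc(-c2cc(=O)c3c(O)cc(OS(=O)(=O)OCC(Cl)(Cl)Cl)cc3o2)cc1OCc1ccccc1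
F6 | step 10 | ammonium 5-hydroxy-2-(3-hydroxy-4-methoxyphenyl)-4-oxo-4H-chromen-7-yl sulfate | COc1ccc(-c2cc(=O)c3c(O)cc(OS(=O)(=O)[O-])cc3o2)cc1O.[NH4+]
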